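**Plan**
- Cuts: the quinone ring is opened at two non-adjacent ring bonds in one move, ring CH–C(=O) and C(OH)–C(side chain). This gives oxalyl chloride and an open-chain 2-methoxy-3-silyloxy-1,3-diene. The diene is cut back to an α-methoxy enone, then to a γ-lactone plus a methoxyvinyl anion, then to a lactone tosylate plus a decyl cuprate.
- Enabling feature: the hydroxyquinone is the enol of a cyclohex-5-ene-1,2,4-trione. Its C(=O)–C(OH) pair is an oxalyl unit, and the other four ring carbons (C-alkyl, C=O, C–OMe, CH) form a 2,3-dioxygenated butadiene whose two ends are both enol-ether β-carbons, so the ring can be built at its final oxidation level.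
- Forward order: the chain is joined first (C10 + C5), then the C2 methoxyvinyl unit, the acetate and the silyl dienol ether; the only ring is closed last by double C-acylation.
- Stereochemistry: the single stereocentre is taken unchanged from (S)-5-(tosyloxymethyl)butyrolactone (L-glutamic acid pool). No step makes or breaks a bond at it and it is never α to a carbonyl.

Key step: step 5

Remark: 10 is drawn as the expected Z silyl enol ether, and 7 and 13 each carry one transient, unassigned centre; none of these elements survives into 14, so they are not controlled.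

**Step 1**
Reactants: 1 (S)-(5-oxotetrahydrofuran-2-yl)methyl 4-methylbenzenesulfonate; 2 decylmagnesium bromide
Product: 4 (R)-5-undecyldihydrofuran-2(3H)-one, via bromomagnesium didecylcuprate 3 (not isolated)
Conditions: CuBr·SMe2 (1.5 equiv), 2 (3.0 equiv), THF, –40 °C; then 1, –40 to –20 °C; aq. NH4Cl
Reagents that add atoms: none
Why: The soft dialkylcuprate displaces the primary tosylate by SN2 (cuprate–sulfonate coupling) faster than it adds to the lactone carbonyl at low temperature; no bond at the stereocentre is touched, and the descriptor changes from S to R only because the new undecyl chain ranks below the ring CH2.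

**Step 2**
Reactants: 4 (R)-5-undecyldihydrofuran-2(3H)-one; 5 methyl vinyl ether
Product: 8 (R)-6-hydroxy-2-methoxyheptadec-1-en-3-one, via 1-methoxyvinyllithium 6 (not isolated), via lithium lactolate 7 (not isolated)
Conditions: 5 (1.5 equiv), t-BuLi (1.2 equiv), THF, –78 to 0 °C; then 4, –78 °C; aq. NH4Cl at –78 °C
Reagents that add atoms: none
Why: α-Lithiation of the vinyl ether gives an acyl-anion-type vinyllithium that should add once to the lactone (organolithium addition to a lactone), because the tetrahedral lactolate 7 does not collapse at –78 °C before the quench, and the open hydroxy enone is favoured over the lactol by conjugation.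

**Step 3**
Reactants: 8 (R)-6-hydroxy-2-methoxyheptadec-1-en-3-one
Product: 9 (R)-2-methoxy-3-oxoheptadec-1-en-6-yl acetate
Conditions: Ac2O, Et3N, DMAP (cat.), CH2Cl2, 0 °C to rt
Reagents that add atoms: acetic anhydride, CC(=O)OC(C)=O
Why: DMAP-catalysed acyl transfer (Steglich-type acetylation) to the secondary alcohol, which should also drain any lactol form into the open-chain acetate.

**Step 4**
Reactants: 9 (R)-2-methoxy-3-oxoheptadec-1-en-6-yl acetate
Product: 10 (R,Z)-3-[(tert-butyldimethylsilyl)oxy]-2-methoxyheptadeca-1,3-dien-6-yl acetate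
Conditions: TBSOTf (1.2 equiv), i-Pr2NEt (2 equiv), CH2Cl2, –78 to 0 °C; pentane/aq. NaHCO3 work-up, filtration through Et3N-deactivated silica
Reagents that add atoms: tert-butyldimethylsilyl trifluoromethanesulfonate, CC(C)(C)[Si](C)(C)OS(=O)(=O)C(F)(F)F
Why: Soft enolisation with a silyl triflate and a hindered amine: the ketone has α-hydrogens on one side only, the acetate is far less acidic and the non-nucleophilic base avoids conjugate addition to the enone, so the cross-conjugated 2-methoxy-3-silyloxy diene should form.

**Step 5**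
Reactants: 10 (R,Z)-3-[(tert-butyldimethylsilyl)oxy]-2-methoxyheptadeca-1,3-dien-6-yl acetate; 11 oxalyl chloride
Product: 14 (R)-1-(2-hydroxy-5-methoxy-3,6-dioxocyclohexa-1,4-dien-1-yl)tridecan-2-yl acetate, via dienyl glyoxylyl chloride 12 (not isolated), via cyclohexenetrione tautomer 13 (not isolated)
Conditions: 11 (1.05 equiv), 2,6-di-tert-butyl-4-methylpyridine (1.2 equiv), CH2Cl2 (0.02 M), slow addition of 10 at –78 °C, then to rt; pH 5 buffer work-up
Reagents that add atoms: none
Why: Proposed new method: the free CH2 end of the methoxy enol ether attacks oxalyl chloride to give an oxocarbenium ion that loses a proton to the hindered pyridine, forming the (E)-β-methoxyvinyl glyoxylyl chloride 12; its acid chloride is then attacked by the β-carbon of the silyl enol ether, chloride removes the silyl group as the silyl chloride, and trione 13 enolises to the hydroxyquinone. The closest known reactions are the acylation of enol ethers by oxalyl chloride, the Mukaiyama-type C-acylation of silyl enol ethers by acid chlorides and the formal [3+2] cyclisations of 1,3-bis(silyloxy)-1,3-dienes with oxalyl chloride; a [4+2] version on a 2,3-dioxygenated diene that ends in a quinone is the untested part. The ring closes in the second acylation as a 6-(enolendo)-exo-trig attack on the acyl chloride. No lasting stereocentre is formed (the ring CH of 13 is lost on enolisation), and the acetoxy-bearing carbon, two atoms from the ring and never α to a carbonyl, is untouched. The step needs the first acylation at the methoxyvinyl end, C- rather than O-acylation in the closure, and the acyl group cis to the silyloxy-bearing carbon in 12: these should be secured by the unsubstituted CH2 terminus against the substituted terminus shielded by the bulky silyl group, by the neutral silyl enol ether (no free enolate), and by the normal E geometry of β-alkoxy enones, which can also equilibrate through the oxocarbenium ion. The ring arrives at the quinone oxidation level, so no redox step follows.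

**Compound list**
1 | (S)-(5-oxotetrahydrofuran-2-yl)methyl 4-methylbenzenesulfonate | Cc1ccc(cc1)S(=O)(=O)OC[C@@H]1CCC(=O)O1 | starting material
2 | decylmagnesium bromide | CCCCCCCCCC[Mg]Br | starting material
3 | bromomagnesium didecylcuprate, (C10H21)2CuMgBr | CCCCCCCCCC[Cu-]CCCCCCCCCC.[Mg+]Br | intermediate (not isolated)
4 | (R)-5-undecyldihydrofuran-2(3H)-one | CCCCCCCCCCC[C@@H]1CCC(=O)O1 | intermediate
5 | methyl vinyl ether | COC=C | starting material
6 | 1-methoxyvinyllithium | [Li]C(OC)=C | intermediate (not isolated)
7 | lithium (5R)-2-(1-methoxyvinyl)-5-undecyltetrahydrofuran-2-olate (both epimers at the lactol carbon) | CCCCCCCCCCC[C@@H]1CCC([O-])(O1)C(OC)=C.[Li+] | intermediate (not isolated)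
8 | (R)-6-hydroxy-2-methoxyheptadec-1-en-3-one | CCCCCCCCCCC[C@H](CCC(=O)C(OC)=C)O | intermediate
9 | (R)-2-methoxy-3-oxoheptadec-1-en-6-yl acetate | CCCCCCCCCCC[C@H](CCC(=O)C(OC)=C)OC(C)=O | intermediate
10 | (R,Z)-3-[(tert-butyldimethylsilyl)oxy]-2-methoxyheptadeca-1,3-dien-6-yl acetate | CCCCCCCCCCC[C@H](C/C=C(\O[Si](C)(C)C(C)(C)C)C(OC)=C)OC(C)=O | intermediate
11 | oxalyl chloride | ClC(=O)C(Cl)=O | starting material
12 | (R,3E,5Z)-8-acetoxy-5-[(tert-butyldimethylsilyl)oxy]-4-methoxy-2-oxononadeca-3,5-dienoyl chloride | CCCCCCCCCCC[C@H](C/C=C(\O[Si](C)(C)C(C)(C)C)/C(OC)=C\C(=O)C(Cl)=O)OC(C)=O | intermediate (not isolated)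
13 | (R)-1-(5-methoxy-2,3,6-trioxocyclohex-4-en-1-yl)tridecan-2-yl acetate (both epimers at the ring CH) | CCCCCCCCCCC[C@H](CC1C(=O)C(=O)C=C(OC)C1=O)OC(C)=O | intermediate (not isolated)
14 | (R)-1-(2-hydroxy-5-methoxy-3,6-dioxocyclohexa-1,4-dien-1-yl)tridecan-2-yl acetate | CCCCCCCCCCC[C@H](CC1=C(O)C(=O)C=C(OC)C1=O)OC(C)=O | target

Total steps: 5. Longest linear sequence: 5 steps (from 1).

**Steps most likely to fail**

Step 5 (proposed new method). What may go wrong: first acylation at the silyl enol ether end followed by O-cyclisation to a furan-2,3-dione; intermolecular acylation to oligomers; or protodesilylation of the diene by the HCl formed. Fallback with known chemistry, setting out from 2 and returning at 14: decylmagnesium bromide 2 opens (R)-epichlorohydrin at the ring CH2 under CuI catalysis (THF, –40 °C) to (R)-1-chlorotridecan-2-ol F1, which NaOH closes to (R)-2-undecyloxirane F2. 1,2,4,5-Tetramethoxybenzene is lithiated between two methoxy groups (n-BuLi, THF, 0 °C) to 2,3,5,6-tetramethoxyphenyllithium F3, which opens F2 at its terminal carbon with BF3·OEt2 at –78 °C to (R)-1-(2,3,5,6-tetramethoxyphenyl)tridecan-2-ol F4. Acetylation (Ac2O, Et3N, DMAP) gives (R)-1-(2,3,5,6-tetramethoxyphenyl)tridecan-2-yl acetate F5, and oxidative demethylation with (NH4)2Ce(NO3)6 in MeCN/H2O at 0 °C gives (R)-1-(2,5-dimethoxy-3,6-dioxocyclohexa-1,4-dien-1-yl)tridecan-2-yl acetate F6. Brief treatment with HClO4 in CH2Cl2/dioxane should cleave the methoxy group next to the side chain, which is twisted out of conjugation and so the more labile vinylogous ester, to give 14. The regiochemistry of this last cleavage and the survival of the acetate would have to be confirmed.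

Step 4. What may go wrong: silyl-triflate-triggered Mukaiyama–Michael oligomerisation of the enone, competing silylation of the acetate, or hydrolysis of the diene on isolation. Fallback, setting out from 8 and returning at 14, leaves the acetate out until the end so that a base-only enolisation becomes possible. 8 is silylated (TBSCl, imidazole, DMF) to (R)-6-[(tert-butyldimethylsilyl)oxy]-2-methoxyheptadec-1-en-3-one F7. Kinetic deprotonation with LiN(SiMe3)2 and trapping with TBSCl/DMPU (THF, –78 °C) gives (R,Z)-3,6-bis[(tert-butyldimethylsilyl)oxy]-2-methoxyheptadeca-1,3-diene F8, which is annulated with 11 as in step 5 to (R)-3-{2-[(tert-butyldimethylsilyl)oxy]tridecyl}-2-hydroxy-5-methoxycyclohexa-2,5-diene-1,4-dione F9. HF·pyridine in THF frees (R)-2-hydroxy-3-(2-hydroxytridecyl)-5-methoxycyclohexa-2,5-diene-1,4-dione F10, and Ac2O/pyridine gives (R)-1-(2-acetoxy-5-methoxy-3,6-dioxocyclohexa-1,4-dien-1-yl)tridecan-2-yl acetate F11. Its quinone enol acetate, a vinylogous anhydride, should be cleaved selectively by aqueous NaHCO3 in THF at 0 °C to give 14.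

Step 2. What may go wrong: collapse of the tetrahedral adduct before the quench with a second addition of the vinyllithium, enolisation of the lactone, or hydrolysis of the enol ether during work-up. Fallback, setting out from 4 and returning at 8: the lactone is opened with MeNH(OMe)·HCl/AlMe3 (CH2Cl2, 0 °C) to (R)-4-hydroxy-N-methoxy-N-methylpentadecanamide F12, which is silylated at once (TESCl, imidazole, DMF) to (R)-N-methoxy-N-methyl-4-[(triethylsilyl)oxy]pentadecanamide F13. 1-Methoxyvinyllithium 6 then gives, through a chelated tetrahedral intermediate that cannot over-add, (R)-2-methoxy-6-[(triethylsilyl)oxy]heptadec-1-en-3-one F14, and buffered fluoride (Bu4NF/AcOH, THF, 0 °C) frees 8.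

**Further compounds**
F1 | step 5 | (R)-1-chlorotridecan-2-ol | CCCCCCCCCCC[C@H](CCl)O
F2 | step 5 | (R)-2-undecyloxirane | CCCCCCCCCCC[C@@H]1CO1
F3 | step 5 | 2,3,5,6-tetramethoxyphenyllithium | [Li]c1c(OC)c(OC)cc(OC)c1OC
F4 | step 5 | (R)-1-(2,3,5,6-tetramethoxyphenyl)tridecan-2-ol | CCCCCCCCCCC[C@H](Cc1c(OC)c(OC)cc(OC)c1OC)O
F5 | step 5 | (R)-1-(2,3,5,6-tetramethoxyphenyl)tridecan-2-yl acetate | CCCCCCCCCCC[C@H](Cc1c(OC)c(OC)cc(OC)c1OC)OC(C)=O
F6 | step 5 | (R)-1-(2,5-dimethoxy-3,6-dioxocyclohexa-1,4-dien-1-yl)tridecan-2-yl acetate | CCCCCCCCCCC[C@H](CC1=C(OC)C(=O)C=C(OC)C1=O)OC(C)=O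
F7 | step 4 | (R)-6-[(tert-butyldimethylsilyl)oxy]-2-methoxyheptadec-1-en-3-one | CCCCCCCCCCC[C@H](CCC(=O)C(OC)=C)O[Si](C)(C)C(C)(C)C
F8 | step 4 | (R,Z)-3,6-bis[(tert-butyldimethylsilyl)oxy]-2-methoxyheptadeca-1,3-diene | CCCCCCCCCCC[C@H](C/C=C(\O[Si](C)(C)C(C)(C)C)C(OC)=C)O[Si](C)(C)C(C)(C)C
F9 | step 4 | (R)-3-{2-[(tert-butyldimethylsilyl)oxy]tridecyl}-2-hydroxy-5-methoxycyclohexa-2,5-diene-1,4-dione | CCCCCCCCCCC[C@H](CC1=C(O)C(=O)C=C(OC)C1=O)O[Si](C)(C)C(C)(C)C
F10 | step 4 | (R)-2-hydroxy-3-(2-hydroxytridecyl)-5-methoxycyclohexa-2,5-diene-1,4-dione | CCCCCCCCCCC[C@H](CC1=C(O)C(=O)C=C(OC)C1=O)O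
F11 | step 4 | (R)-1-(2-acetoxy-5-methoxy-3,6-dioxocyclohexa-1,4-dien-1-yl)tridecan-2-yl acetate | CCCCCCCCCCC[C@H](CC1=C(OC(C)=O)C(=O)C=C(OC)C1=O)OC(C)=O
F12 | step 2 | (R)-4-hydroxy-N-methoxy-N-methylpentadecanamide | CCCCCCCCCCC[C@H](CCC(=O)N(C)OC)O
F13 | step 2 | (R)-N-methoxy-N-methyl-4-[(triethylsilyl)oxy]pentadecanamide | CCCCCCCCCCC[C@H](CCC(=O)N(C)OC)O[Si](CC)(CC)CC
F14 | step 2 | (R)-2-methoxy-6-[(triethylsilyl)oxy]heptadec-1-en-3-one | CCCCCCCCCCC[C@H](CCC(=O)C(OC)=C)O[Si](CC)(CC)CC
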